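Atom labels are the germacrane labels of the target: ring C1–C10 (C1 ketone, C14 methyl on C10, C15 methyl on C4), butenolide carbons C11–C13 (C12 carbonyl, C13 acetoxymethyl), lactone oxygen on C6. Ten-membered intermediates that lack C11–C13 are named as 11,12,13-trinorgermacranes; the allene in them is C2=C1=C10.

## The problem

The target is a ten-membered carbocycle fused at C6–C7 to a butenolide through the tetrasubstituted C7=C11 bond. Closing such a ring directly is penalised by strain, and the formed ring is prone to transannular attack (C4–O on the C1 ketone, C2 on the butenolide). There are five stereocentres: the contiguous C4/C5/C6 triad (trans-4,5-epoxide, C5–O and C6–O threo), and C8 and C10, each 1,3 to its neighbour across sp2 C7 and methylene C9. Ordinary 1,2-induction from the triad cannot reach C8 or C10, so these must be set through the ring itself or by transfer of chirality. The three esters differ in kind: a tertiary acetate beside a ketone, a primary allylic acetate that is a vinylogous leaving group, and a secondary tiglate. Together with the C6–H of the butenolide and the epoxide they exclude strong base, strong acid and reducing metals late in the route. The feature that opens the way is that C7 and C2 face each other across the ring. A C2–C7 bond would split the ring into the six-membered ring C2–C3–C4–C5–C6–C7, which holds the whole triad, and the arc C8–C9–C10–C1. Read with a ketone at C7 and an allene at C2=C1=C10, that arc is the product side of an oxy-Cope shift. Two further relations make the six-membered ring able to carry the oxygen pattern: the C1 ketone/C10 carbinol pair is a doubly oxidised allene, and the trans-4,5-epoxide/C6 carbinol is the Payne isomer of a cis-5,6-epoxide with a syn C4 alcohol.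

## Retrosynthesis

**23 to 19.** The two acetate C–O bonds are cut first (diol 22). The C1 carbonyl oxygen and the C10–O bond are then removed together to give allene 19. This is preferred to enolate oxygenation at C10 because the ring would then hold two ketones and a base-labile butenolide. The allene axis also encodes C10, so the forward step only has to deliver oxygen to the C1=C10 π bond on the side away from C3 and a hydrogen to C2.

**19 to 12 + 16.** The butenolide is cut at C7=C11 and at the C12–O6 ester bond (19 from 18 from 17). This leaves acyloin 12 (C6–OH, C7 ketone) and phosphonate acid 16, which carries C11–C13 with the C13 oxygen as a 4-methoxybenzyl ether. Building the lactone on a ketone already in the ring avoids a tetrasubstituted alkenyl metal and needs only a five-membered-ring olefination.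

**12 to 10.** The C4–O bond of the epoxide is cut and the oxygen moved back to C5–C6. A trans-epoxide cannot exist in a six-membered ring, but its Payne partner 10 (cis-5,6-epoxide, syn C4–O) can. The forward shift inverts C5, which gives the trans geometry and the threo C5/C6 relation in one event.

**10 to 7 (key).** The C9–C10 bond is cut and C2–C7 re-formed; the tiglate and its C8 oxygen are removed. The ten-membered allenyl ketone becomes the cyclohexanol 7 with a vinyl group on C7 and a propynyl group on C2. Against closing the ring by an end-to-end C–C bond formation, this cut never closes a ten-membered ring: it is revealed from a six-membered one. Compound 7 has no medium ring and no C8 or C10 centre. The forward step must give the [3,3] shift, an enolate of defined geometry and face, and an allene whose axis follows from C2.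

**7 to 1.** Three C–C bonds are cut, each made by a nucleophile adding anti to the one epoxide: vinyl to the C7 ketone (6), methyl to the C4 ketone (4 from 3), propynyl in 1,4-fashion to C2 (3 from 2). Acetal hydrolysis and silylation (5, 6) lie between. The epoxide itself comes from desymmetrising the achiral dienone 1. A single reagent-controlled step thus fixes the absolute configuration and every later centre is relayed from it.

**16 to 13 + 14.** The C13–O bond is cut: oxa-Michael addition of alcohol 14 to vinylphosphonate 13 gives 15, and saponification gives 16.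

## Roads not taken

Alternative 1: The most obvious cut is C6–C7 together with the lactone C–O bond. The forward step is an intramolecular Nozaki–Hiyama–Kishi coupling of the iodoalkenoate aldehyde A1 (CrCl2, NiCl2 cat.), followed by lactonisation to 23.
- It closes the strained ten-membered ring end to end, with a trans-epoxide and a tetrasubstituted alkene already in the chain.
- C6 is set in the ring-closing event itself.
- The α-acetoxy ketone of A1 is reducible by divalent chromium.
- A1 needs a long acyclic sequence with separate control of C4/C5, C8 and C10 and a stereodefined tetrasubstituted iodoalkene.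

The chosen plan forms no medium ring by closure and draws all centres from one epoxide.

Alternative 2: Cut C2–C3 after adding a CO2 bridge. The forward step is a Tsuji–Trost-type decarboxylative allylation (Pd(PPh3)4, zerovalent palladium) that contracts the twelve-membered β-keto lactone A2 to the cyclodecenone A3.
- The π-allyl unit flanks C6, so the butenolide cannot be present (its C6–O bond would ionise).
- The C7 ketone makes C6–H both allylic and α to a carbonyl.
- The enolate can close to an eight- or a ten-membered ring.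
- The epoxide would have to be added last under conformational control only.
- A2 again needs a long acyclic run-up.

Alternative 3: Run the oxy-Cope across the other transannular bond, C1–C6. The forward step takes cyclohexanol A4 (isopropenyl on C1, ethynyl on C6) to the allene A5, with C10 from the enolate and C6/C8 from the allene.
- The stereochemical relay is also coherent, but ring C1–C6 cannot carry a trans-epoxide or an E-alkene.
- C4/C5 would have to travel as a trans-diol, to be turned into the alkene by Corey–Winter elimination and re-epoxidised: at least three more steps, with the epoxide face left to the ring.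
- The shift needs a terminal alkyne, whose acidic C–H competes with the alkoxide.
- A4 has four contiguous centres made by epoxide opening.

In the chosen orientation the Payne shift delivers the epoxide and the C6 carbinol without extra steps.

Key step: step 7

Assumption: the tartrate-mediated epoxidation of 1 is taken to give the (1S,6R)-epoxide 2 with D-(−)-diisopropyl tartrate; if the sense is the opposite, the L-tartrate is used.

Assumption: 1, 13, 14 and the reagents named in the Conditions lines are taken as commercially available.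

## Route

Step 1
Reactants: 1 4,4-dimethoxycyclohexa-2,5-dien-1-one
Product: 2 (1S,6R)-5,5-dimethoxy-7-oxabicyclo[4.1.0]hept-3-en-2-one
Conditions: Ph3COOH, NaN(SiMe3)2, D-(−)-diisopropyl tartrate, toluene, −50 °C; aq NH4Cl
Reagents that add atoms: trityl hydroperoxide, OOC(c1ccccc1)(c1ccccc1)c1ccccc1
Why: Tartrate-mediated nucleophilic (Weitz–Scheffer type) epoxidation of a quinone monoketal; the chiral sodium tartrate–hydroperoxide aggregate should select one of the two enantiotopic faces of an enone arm, which sets C5 and C6 together as a cis-epoxide, and the epoxy enone is less reactive than 1, so one equivalent of oxidant should stop at the mono-epoxide.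

Step 2
Reactants: 2 (1S,6R)-5,5-dimethoxy-7-oxabicyclo[4.1.0]hept-3-en-2-one
Product: 3 (1S,4S,6R)-5,5-dimethoxy-4-(prop-1-yn-1-yl)-7-oxabicyclo[4.1.0]heptan-2-one
Conditions: MeC≡CAlMe2 (from MeC≡CLi and Me2AlCl), Ni(acac)2 (5 mol %), i-Bu2AlH (5 mol %), Et2O, −5 °C
Reagents that add atoms: dimethyl(prop-1-yn-1-yl)aluminium, CC#C[Al](C)C
Why: Nickel-catalysed conjugate addition of an alkynylalane to the remaining enone (1,4-alkynylation of an s-trans enone); the nucleophile should enter C2 on the face opposite the epoxide oxygen, which sets C2, and at −5 °C the catalysed 1,4-addition should outrun opening of the epoxide by the alane.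

Step 3
Reactants: 3 (1S,4S,6R)-5,5-dimethoxy-4-(prop-1-yn-1-yl)-7-oxabicyclo[4.1.0]heptan-2-one
Product: 4 (1S,2R,4S,6R)-5,5-dimethoxy-2-methyl-4-(prop-1-yn-1-yl)-7-oxabicyclo[4.1.0]heptan-2-ol
Conditions: MeMgBr, CeCl3, THF, −78 °C
Reagents that add atoms: methylmagnesium bromide, C[Mg]Br
Why: 1,2-Addition of a Grignard reagent (with CeCl3) to the α,β-epoxy ketone; methyl should add anti to the adjacent epoxide C–O bond, so the new C4 hydroxyl is cis to the epoxide, and CeCl3 suppresses enolisation at C3.

Step 4
Reactants: 4 (1S,2R,4S,6R)-5,5-dimethoxy-2-methyl-4-(prop-1-yn-1-yl)-7-oxabicyclo[4.1.0]heptan-2-ol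
Product: 5 (1R,3S,5R,6S)-5-hydroxy-5-methyl-3-(prop-1-yn-1-yl)-7-oxabicyclo[4.1.0]heptan-2-one
Conditions: PPTS (cat.), acetone/H2O, 40 °C
Reagents that add atoms: water, O
Why: Acid-catalysed acetal hydrolysis unmasks the C7 ketone; the pyridinium acid is too weak to open the epoxide or ionise the tertiary alcohol, and no stereocentre is touched.

Step 5
Reactants: 5 (1R,3S,5R,6S)-5-hydroxy-5-methyl-3-(prop-1-yn-1-yl)-7-oxabicyclo[4.1.0]heptan-2-one
Product: 6 (1R,3S,5R,6S)-5-methyl-3-(prop-1-yn-1-yl)-5-(triethylsilyloxy)-7-oxabicyclo[4.1.0]heptan-2-one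
Conditions: Et3SiOTf, 2,6-lutidine, CH2Cl2, −78 °C
Reagents that add atoms: triethylsilyl trifluoromethanesulfonate, CC[Si](CC)(CC)OS(=O)(=O)C(F)(F)F
Why: Silylation of the tertiary alcohol with a silyl triflate and a hindered pyridine base; the C4 oxygen is masked so that it cannot be acylated or start a Payne shift in step 7, and it is set free again by fluoride in step 8.

Step 6
Reactants: 6 (1R,3S,5R,6S)-5-methyl-3-(prop-1-yn-1-yl)-5-(triethylsilyloxy)-7-oxabicyclo[4.1.0]heptan-2-one
Product: 7 (1R,2S,3S,5R,6S)-2-ethenyl-5-methyl-3-(prop-1-yn-1-yl)-5-(triethylsilyloxy)-7-oxabicyclo[4.1.0]heptan-2-ol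
Conditions: CH2=CHMgBr, CeCl3, THF, −78 °C
Reagents that add atoms: vinylmagnesium bromide, C=C[Mg]Br
Why: 1,2-Addition of a vinylcerium reagent, whose low basicity should leave the α-alkynyl ketone un-enolised; attack anti to the epoxide oxygen (axial on the chair that keeps methyl and propynyl equatorial) sets C7 with the hydroxyl cis to the epoxide and the vinyl group cis to the propynyl group.

Step 7
Reactants: 7 (1R,2S,3S,5R,6S)-2-ethenyl-5-methyl-3-(prop-1-yn-1-yl)-5-(triethylsilyloxy)-7-oxabicyclo[4.1.0]heptan-2-ol
Product: 10 (P,4R,5S,6R,8S)-5,6-epoxy-7-oxo-4-(triethylsilyloxy)-11,12,13-trinorgermacra-1(2),1(10)-dien-8-yl (E)-2-methylbut-2-enoate, via ring-expanded potassium enolate 8 (not isolated), via potassium C8-alkoxide 9 (not isolated)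
Conditions: KN(SiMe3)2, 18-crown-6, THF, −78 → 20 °C; then 2-(phenylsulfonyl)-3-phenyloxaziridine, −78 °C; then (E)-2-methylbut-2-enoyl chloride, −78 → 0 °C
Reagents that add atoms: 2-(phenylsulfonyl)-3-phenyloxaziridine, O=S(=O)(N1OC1c1ccccc1)c1ccccc1; (E)-2-methylbut-2-enoyl chloride, C/C=C(\C)C(Cl)=O
Why: Deprotonation gives the potassium alkoxide of 7, whose vinyl (C8=C9) and propynyl (C1≡C10) arms are gauche on the C7–C2 bond; a chair-like [3,3] shift (the acetylenic form of the anionic oxy-Cope rearrangement) breaks C2–C7 and joins C9 to C10, so the six-membered ring is enlarged by four atoms to the ten-membered enolate 8 and no ring is closed end to end. The closest known reaction type is the alkoxide-accelerated oxy-Cope ring expansion of 1,2-dialkenyl- and 2-alkynyl-1-alkenylcyclohexanols to cyclodecenone enolates, with oxygenation of the enolate in the same flask. The allene axis is fixed by C2 alone, because bond breaking and bond making are suprafacial on the propargyl unit, so C9 ends on the side of C10 from which C7 left. The chair that keeps the C4 methyl and the propynyl group equatorial on the cyclohexane has C6 equatorial on the carbinol carbon; it should give the enolate with C6 and C9 trans, and the rest of the ring then lies on one face of that enolate. The oxaziridine should therefore deliver oxygen to C8 on the open outer face, which corresponds to 8S, and acylation of alkoxide 9 does not touch the new centre. The step needs the shift to outrun base-induced side reactions: C7–O is cis to the epoxide so no Payne shift can occur in the six-membered ring, C4–O is silylated, the alkyne is internal so no acetylide forms, and the enolate is trapped cold before transannular ene or Favorskii-type reactions can set in.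

Step 8
Reactants: 10 (P,4R,5S,6R,8S)-5,6-epoxy-7-oxo-4-(triethylsilyloxy)-11,12,13-trinorgermacra-1(2),1(10)-dien-8-yl (E)-2-methylbut-2-enoate
Product: 12 (P,4R,5R,6R,8S)-4,5-epoxy-6-hydroxy-7-oxo-11,12,13-trinorgermacra-1(2),1(10)-dien-8-yl (E)-2-methylbut-2-enoate, via C4 alkoxide 11 (not isolated)
Conditions: Bu4NF, THF, −20 → 0 °C; aq NH4Cl
Reagents that add atoms: none
Why: Fluoride removes the triethylsilyl group, and the C4 alkoxide 11, which can now reach the back of C5 in the flexible ten-membered ring, opens the 5,6-epoxide with inversion at C5 (Payne rearrangement); this gives the trans-4,5-epoxide and the C6 hydroxyl in the threo relation of the target, with C6 keeping the configuration of the original epoxide. The shift is pulled forward by the more substituted epoxide and the more acidic α-ketol.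

Step 9
Reactants: 13 ethyl 2-(diethoxyphosphoryl)acrylate; 14 4-methoxybenzyl alcohol
Product: 15 ethyl 2-(diethoxyphosphoryl)-3-[(4-methoxybenzyl)oxy]propanoate
Conditions: KOt-Bu (10 mol %), THF, 0 °C
Reagents that add atoms: none
Why: Base-catalysed oxa-Michael addition of the alcohol to the doubly activated vinylphosphonate; the α-carbon formed becomes sp2 in step 12, so its configuration is of no consequence.

Step 10
Reactants: 15 ethyl 2-(diethoxyphosphoryl)-3-[(4-methoxybenzyl)oxy]propanoate
Product: 16 2-(diethoxyphosphoryl)-3-[(4-methoxybenzyl)oxy]propanoic acid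
Conditions: LiOH, THF/H2O, 0 °C; then 1 M HCl
Reagents that add atoms: lithium hydroxide, [Li+].[OH-]
Why: Saponification of the carboxylic ester, which is much faster than hydrolysis of the phosphonate esters; the cold conditions limit retro-Michael loss of the benzyl alcohol.

Step 11
Reactants: 12 (P,4R,5R,6R,8S)-4,5-epoxy-6-hydroxy-7-oxo-11,12,13-trinorgermacra-1(2),1(10)-dien-8-yl (E)-2-methylbut-2-enoate; 16 2-(diethoxyphosphoryl)-3-[(4-methoxybenzyl)oxy]propanoic acid
Product: 17 (P,4R,5R,6R,8S)-4,5-epoxy-7-oxo-8-[(E)-2-methylbut-2-enoyloxy]-11,12,13-trinorgermacra-1(2),1(10)-dien-6-yl 2-(diethoxyphosphoryl)-3-[(4-methoxybenzyl)oxy]propanoate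
Conditions: DCC, DMAP (cat.), CH2Cl2, 0 °C
Reagents that add atoms: none
Why: Carbodiimide (Steglich) esterification of the secondary α-ketol; the near-neutral conditions should leave the epoxide, the allene and the tiglate alone and should not enolise the ketone.

Step 12
Reactants: 17 (P,4R,5R,6R,8S)-4,5-epoxy-7-oxo-8-[(E)-2-methylbut-2-enoyloxy]-11,12,13-trinorgermacra-1(2),1(10)-dien-6-yl 2-(diethoxyphosphoryl)-3-[(4-methoxybenzyl)oxy]propanoate
Product: 18 (P,4R,5R,6S,8S)-4,5-epoxy-13-[(4-methoxybenzyl)oxy]-8-[(E)-2-methylbut-2-enoyloxy]germacra-1(2),1(10),7(11)-trien-12,6-olide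
Conditions: LiCl, DBU, MeCN, 0 → 20 °C
Reagents that add atoms: none
Why: Intramolecular Horner–Wadsworth–Emmons olefination under LiCl/amidine conditions; the phosphonate anion attacks the C7 ketone (5-exo-trig) and the five-membered ring forms the tetrasubstituted C7=C11 bond with the only geometry the butenolide allows, without touching C6 or C8.

Step 13
Reactants: 18 (P,4R,5R,6S,8S)-4,5-epoxy-13-[(4-methoxybenzyl)oxy]-8-[(E)-2-methylbut-2-enoyloxy]germacra-1(2),1(10),7(11)-trien-12,6-olide
Product: 19 (P,4R,5R,6S,8S)-4,5-epoxy-13-hydroxy-8-[(E)-2-methylbut-2-enoyloxy]germacra-1(2),1(10),7(11)-trien-12,6-olide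
Conditions: DDQ, CH2Cl2/pH 7 buffer, 0 °C
Reagents that add atoms: none
Why: Oxidative cleavage of the 4-methoxybenzyl ether with DDQ; the electron-poor butenolide and tiglate alkenes, the allene and the epoxide should not be oxidised under buffered conditions.

Step 14
Reactants: 19 (P,4R,5R,6S,8S)-4,5-epoxy-13-hydroxy-8-[(E)-2-methylbut-2-enoyloxy]germacra-1(2),1(10),7(11)-trien-12,6-olide
Product: 22 (4R,5R,6S,8S,10R)-4,5-epoxy-10,13-dihydroxy-1-oxo-8-[(E)-2-methylbut-2-enoyloxy]germacr-7(11)-en-12,6-olide, via spirodiepoxide 20 (not isolated), via iodo ketone 21 (not isolated)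
Conditions: dimethyldioxirane (acetone), CH2Cl2, −40 → 0 °C; then Bu4NI, AcOH, THF, −20 → 0 °C
Reagents that add atoms: dimethyldioxirane, CC1(C)OO1
Why: Dimethyldioxirane should epoxidise both π bonds of the allene to the spirodiepoxide 20 (known on acyclic and medium-ring allenes); the C1=C10 bond is attacked on the side away from ring carbon C3, which with the P axis places oxygen on C10 as in 10R. Iodide opens 20 at the secondary C2, collapse gives the C1 ketone and the C10 hydroxyl, and iodide with acetic acid reduces the α-iodo ketone 21 to the methylene. The enoate alkenes are too electron-poor for the dioxirane.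

Step 15
Reactants: 22 (4R,5R,6S,8S,10R)-4,5-epoxy-10,13-dihydroxy-1-oxo-8-[(E)-2-methylbut-2-enoyloxy]germacr-7(11)-en-12,6-olide
Product: 23 (4R,5R,6S,8S,10R)-10,13-diacetoxy-4,5-epoxy-1-oxo-8-[(E)-2-methylbut-2-enoyloxy]germacr-7(11)-en-12,6-olide (CNP0175424.1)
Conditions: Ac2O, Et3N, DMAP, CH2Cl2, 20 °C
Reagents that add atoms: acetic anhydride, CC(=O)OC(C)=O
Why: DMAP-catalysed acetylation of the primary allylic alcohol and, more slowly, of the tertiary α-ketol; no stereocentre is affected and the product is the target.

## Compound list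

1 | 4,4-dimethoxycyclohexa-2,5-dien-1-one | COC1(OC)C=CC(=O)C=C1 | starting material
2 | (1S,6R)-5,5-dimethoxy-7-oxabicyclo[4.1.0]hept-3-en-2-one | O=C1C=CC(OC)(OC)[C@@H]2O[C@H]12 | intermediate
3 | (1S,4S,6R)-5,5-dimethoxy-4-(prop-1-yn-1-yl)-7-oxabicyclo[4.1.0]heptan-2-one | O=C1C[C@@H](C#CC)C(OC)(OC)[C@@H]2O[C@H]12 | intermediate
4 | (1S,2R,4S,6R)-5,5-dimethoxy-2-methyl-4-(prop-1-yn-1-yl)-7-oxabicyclo[4.1.0]heptan-2-ol | C[C@@]1(O)C[C@@H](C#CC)C(OC)(OC)[C@@H]2O[C@H]12 | intermediate
5 | (1R,3S,5R,6S)-5-hydroxy-5-methyl-3-(prop-1-yn-1-yl)-7-oxabicyclo[4.1.0]heptan-2-one | C[C@@]1(O)C[C@@H](C#CC)C(=O)[C@@H]2O[C@H]12 | intermediate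
6 | (1R,3S,5R,6S)-5-methyl-3-(prop-1-yn-1-yl)-5-(triethylsilyloxy)-7-oxabicyclo[4.1.0]heptan-2-one | C[C@@]1(O[Si](CC)(CC)CC)C[C@@H](C#CC)C(=O)[C@@H]2O[C@H]12 | intermediate
7 | (1R,2S,3S,5R,6S)-2-ethenyl-5-methyl-3-(prop-1-yn-1-yl)-5-(triethylsilyloxy)-7-oxabicyclo[4.1.0]heptan-2-ol | C=C[C@@]1(O)[C@@H]2O[C@@H]2[C@](C)(O[Si](CC)(CC)CC)C[C@H]1C#CC | intermediate
8 | potassium enolate (C7(O−)=C8, O cis to C9) of the ring-expanded (P)-allene, (4R,5S,6R)-5,6-epoxy-4-(triethylsilyloxy)-11,12,13-trinorgermacrane skeleton | [K+].[O-]\C1=C/CC(C)=[C@@]=C([H])C[C@@](C)(O[Si](CC)(CC)CC)[C@H]2O[C@@H]12 | intermediate (not isolated)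
9 | potassium (8S)-alkoxide of the (P,4R,5S,6R)-5,6-epoxy-7-oxo-4-(triethylsilyloxy)-11,12,13-trinorgermacra-1(2),1(10)-diene | [K+].[O-][C@H]1CC(C)=[C@@]=C([H])C[C@@](C)(O[Si](CC)(CC)CC)[C@H]2O[C@H]2C1=O | intermediate (not isolated)
10 | (P,4R,5S,6R,8S)-5,6-epoxy-7-oxo-4-(triethylsilyloxy)-11,12,13-trinorgermacra-1(2),1(10)-dien-8-yl (E)-2-methylbut-2-enoate | C/C=C(\C)C(=O)O[C@H]1CC(C)=[C@@]=C([H])C[C@@](C)(O[Si](CC)(CC)CC)[C@H]2O[C@H]2C1=O | intermediate
11 | tetrabutylammonium C4-alkoxide of desilylated 10 | C/C=C(\C)C(=O)O[C@H]1CC(C)=[C@@]=C([H])C[C@@](C)([O-])[C@H]2O[C@H]2C1=O.CCCC[N+](CCCC)(CCCC)CCCC | intermediate (not isolated)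
12 | (P,4R,5R,6R,8S)-4,5-epoxy-6-hydroxy-7-oxo-11,12,13-trinorgermacra-1(2),1(10)-dien-8-yl (E)-2-methylbut-2-enoate | C/C=C(\C)C(=O)O[C@H]1CC(C)=[C@@]=C([H])C[C@@]2(C)O[C@@H]2[C@@H](O)C1=O | intermediate
13 | ethyl 2-(diethoxyphosphoryl)acrylate | CCOC(=O)C(=C)P(=O)(OCC)OCC | starting material
14 | 4-methoxybenzyl alcohol | COc1ccc(CO)cc1 | starting material
15 | ethyl 2-(diethoxyphosphoryl)-3-[(4-methoxybenzyl)oxy]propanoate | CCOC(=O)C(COCc1ccc(OC)cc1)P(=O)(OCC)OCC | intermediate
16 | 2-(diethoxyphosphoryl)-3-[(4-methoxybenzyl)oxy]propanoic acid | OC(=O)C(COCc1ccc(OC)cc1)P(=O)(OCC)OCC | intermediate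
17 | (P,4R,5R,6R,8S)-4,5-epoxy-7-oxo-8-[(E)-2-methylbut-2-enoyloxy]-11,12,13-trinorgermacra-1(2),1(10)-dien-6-yl 2-(diethoxyphosphoryl)-3-[(4-methoxybenzyl)oxy]propanoate | C/C=C(\C)C(=O)O[C@H]1CC(C)=[C@@]=C([H])C[C@@]2(C)O[C@@H]2[C@@H](OC(=O)C(COCc2ccc(OC)cc2)P(=O)(OCC)OCC)C1=O | intermediate
18 | (P,4R,5R,6S,8S)-4,5-epoxy-13-[(4-methoxybenzyl)oxy]-8-[(E)-2-methylbut-2-enoyloxy]germacra-1(2),1(10),7(11)-trien-12,6-olide | C/C=C(\C)C(=O)O[C@H]1CC(C)=[C@@]=C([H])C[C@@]2(C)O[C@@H]2[C@H]2OC(=O)C(COCc3ccc(OC)cc3)=C12 | intermediate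
19 | (P,4R,5R,6S,8S)-4,5-epoxy-13-hydroxy-8-[(E)-2-methylbut-2-enoyloxy]germacra-1(2),1(10),7(11)-trien-12,6-olide | C/C=C(\C)C(=O)O[C@H]1CC(C)=[C@@]=C([H])C[C@@]2(C)O[C@@H]2[C@H]2OC(=O)C(CO)=C12 | intermediate
20 | (4R,5R,6S,8S,10R)-1,2:1,10:4,5-triepoxy-13-hydroxy-8-[(E)-2-methylbut-2-enoyloxy]germacr-7(11)-en-12,6-olide (spirodiepoxide at C1; C1 and C2 configuration not controlled, erased in the next event) | C/C=C(\C)C(=O)O[C@H]1C[C@@]3(C)OC34OC4C[C@@]2(C)O[C@@H]2[C@H]2OC(=O)C(CO)=C12 | intermediate (not isolated)
21 | (4R,5R,6S,8S,10R)-4,5-epoxy-10,13-dihydroxy-2-iodo-1-oxo-8-[(E)-2-methylbut-2-enoyloxy]germacr-7(11)-en-12,6-olide | C/C=C(\C)C(=O)O[C@H]1C[C@@](C)(O)C(=O)C(I)C[C@@]2(C)O[C@@H]2[C@H]2OC(=O)C(CO)=C12 | intermediate (not isolated)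
22 | (4R,5R,6S,8S,10R)-4,5-epoxy-10,13-dihydroxy-1-oxo-8-[(E)-2-methylbut-2-enoyloxy]germacr-7(11)-en-12,6-olide | C/C=C(\C)C(=O)O[C@H]1C[C@@](C)(O)C(=O)CC[C@@]2(C)O[C@@H]2[C@H]2OC(=O)C(CO)=C12 | intermediate
23 | (4R,5R,6S,8S,10R)-10,13-diacetoxy-4,5-epoxy-1-oxo-8-[(E)-2-methylbut-2-enoyloxy]germacr-7(11)-en-12,6-olide (CNP0175424.1) | C/C=C(\C)C(=O)O[C@H]1C[C@@](C)(OC(C)=O)C(=O)CC[C@@]2(C)O[C@@H]2[C@H]2OC(=O)C(COC(C)=O)=C12 | target

## Step count and risks

Total step count: 15. Longest linear sequence: 13 steps (steps 1–8 and 11–15; steps 9 and 10 make fragment 16).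

Least certain steps:

**Step 7 (key step).** The [3,3] shift onto an internal alkyne may be slow. Fragmentation of the epoxy alkoxide could then compete, and after the shift so could displacement at the epoxide by the enolate carbon (Favorskii-type contraction) or a transannular ene reaction of the allenyl ketone. If the ring flips before the enolate is trapped, oxygen is delivered to both faces and C8 selectivity is lost. The fallback sets out from 7 and replaces the anionic cascade by a neutral sequence. N-(Trimethylsilyl)imidazole gives the trimethylsilyl ether F1. Thermal siloxy-Cope rearrangement (o-dichlorobenzene, 180 °C) gives the ring-expanded silyl enol ether F2. Rubottom oxidation (m-CPBA, NaHCO3; then citric acid in MeOH) gives the ketol F3. F3 is esterified with (E)-2-methylbut-2-enoyl chloride and DMAP, or by Mitsunobu reaction with tiglic acid if the C8 epimer is formed, and the route is rejoined at 10.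

**Step 2.** The Lewis-acidic alane may open the epoxide or add 1,2, and discrimination between the two faces at C2 may be poor, because the epoxide is two bonds away from the reacting carbon. The fallback sets out from 2. Rhodium-catalysed conjugate addition of (triisopropylsilyl)acetylene ([Rh(OH)(cod)]2, DTBM-SEGPHOS of the matching hand, dioxane, 80 °C) gives the silylalkynyl ketone F4. MeMgBr/CeCl3 gives the tertiary alcohol F5. Bu4NF gives the terminal alkyne F6. Double deprotonation (n-BuLi, 2 equiv) and C-methylation with MeI rejoin the route at 4.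

**Step 8.** Under the basic conditions of the Payne shift the C6 alkoxide may attack the neighbouring tiglate (acyl shift from O8 to O6 through a six-membered orthoester anion), or the C8–H beside the ketone may be removed with loss of configuration. The fallback sets out from 7 and keeps esters away from this step. Step 7 is quenched with aq NH4Cl after the oxygenation, which gives the free ketol F3. Bu4NF then gives, by desilylation and Payne shift, the diol F7. The less hindered C8 hydroxyl is acylated selectively ((E)-2-methylbut-2-enoyl chloride, 2,4,6-collidine, −40 °C) and the route is rejoined at 12.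

**Step 12.** The phosphonate anion may expel 4-methoxybenzyl oxide by β-elimination faster than it adds to the hindered, doubly α-oxygenated ketone, and the base may epimerise C8 before the ketone is consumed. The fallback sets out from 12. Heating with 2,2-dimethyl-1,3-dioxane-4,6-dione (toluene, 80 °C) gives the malonic half-ester F8. Intramolecular Knoevenagel condensation (piperidinium acetate) gives the butenolide acid F9. Reduction of the acid through its mixed anhydride (i-BuOCOCl, N-methylmorpholine; NaBH4, −30 °C) rejoins the route at 19.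

**Step 14.** Epoxidation may not stop cleanly at the spirodiepoxide or may lack face selectivity at C1=C10, and iodide with acid may open the 4,5-epoxide. The fallback sets out from 19 and uses a different oxidation. Dihydroxylation of the more substituted allene π bond with OsO4 (cat.) and N-methylmorpholine N-oxide gives an enol that tautomerises directly to 22. No compound outside the list is made (F0).

## Further compounds

F1 | step 7 | trimethylsilyl ether of 7 | C=C[C@@]1(O[Si](C)(C)C)[C@@H]2O[C@@H]2[C@](C)(O[Si](CC)(CC)CC)C[C@H]1C#CC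
F2 | step 7 | ring-expanded trimethylsilyl enol ether (C7(OSiMe3)=C8, (P)-allene, 5,6-epoxide, 4-OSiEt3) | C[Si](C)(C)O\C1=C/CC(C)=[C@@]=C([H])C[C@@](C)(O[Si](CC)(CC)CC)[C@H]2O[C@@H]12
F3 | step 7 | (P,4R,5S,6R,8S)-5,6-epoxy-8-hydroxy-4-(triethylsilyloxy)-11,12,13-trinorgermacra-1(2),1(10)-dien-7-one | O[C@H]1CC(C)=[C@@]=C([H])C[C@@](C)(O[Si](CC)(CC)CC)[C@H]2O[C@H]2C1=O
F4 | step 2 | (1S,4S,6R)-5,5-dimethoxy-4-[(triisopropylsilyl)ethynyl]-7-oxabicyclo[4.1.0]heptan-2-one | O=C1C[C@@H](C#C[Si](C(C)C)(C(C)C)C(C)C)C(OC)(OC)[C@@H]2O[C@H]12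
F5 | step 2 | (1S,2R,4S,6R)-5,5-dimethoxy-2-methyl-4-[(triisopropylsilyl)ethynyl]-7-oxabicyclo[4.1.0]heptan-2-ol | C[C@@]1(O)C[C@@H](C#C[Si](C(C)C)(C(C)C)C(C)C)C(OC)(OC)[C@@H]2O[C@H]12
F6 | step 2 | (1S,2R,4S,6R)-4-ethynyl-5,5-dimethoxy-2-methyl-7-oxabicyclo[4.1.0]heptan-2-ol | C[C@@]1(O)C[C@@H](C#C)C(OC)(OC)[C@@H]2O[C@H]12
F7 | step 8 | (P,4R,5R,6R,8S)-4,5-epoxy-6,8-dihydroxy-11,12,13-trinorgermacra-1(2),1(10)-dien-7-one | O[C@H]1CC(C)=[C@@]=C([H])C[C@@]2(C)O[C@@H]2[C@@H](O)C1=O
F8 | step 12 | C6 hydrogen malonate of 12 | C/C=C(\C)C(=O)O[C@H]1CC(C)=[C@@]=C([H])C[C@@]2(C)O[C@@H]2[C@@H](OC(=O)CC(=O)O)C1=O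
F9 | step 12 | (P,4R,5R,6S,8S)-4,5-epoxy-8-[(E)-2-methylbut-2-enoyloxy]-12,6-olide-germacra-1(2),1(10),7(11)-trien-13-oic acid | C/C=C(\C)C(=O)O[C@H]1CC(C)=[C@@]=C([H])C[C@@]2(C)O[C@@H]2[C@H]2OC(=O)C(C(=O)O)=C12
F0 | step 14 | none | none
A1 | alternative 1 | acyclic (Z)-iodoalkenoate aldehyde: methyl ester, C6 aldehyde, (4R,5S)-epoxide, C1 ketone, (10R)-acetate, (8S)-tiglate, C7 iodide cis to the ester | O=C[C@H]1O[C@]1(C)CCC(=O)[C@](C)(OC(C)=O)C[C@H](OC(=O)/C(C)=C/C)/C(I)=C(\COC(C)=O)C(=O)OC
A2 | alternative 2 | twelve-membered allyl β-keto lactone (C3–O–CO–C2), (E)-C4=C5, (6R)-OSiMe2t-Bu, C7 ketone, (8S)-tiglate, (10R)-acetate | C/C=C(\C)C(=O)O[C@H]1C[C@@](C)(OC(C)=O)C(=O)CC(=O)OC/C(C)=C/[C@@H](O[Si](C)(C)C(C)(C)C)C1=O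
A3 | alternative 2 | ring-contracted (E)-cyclodec-4-ene-1,7-dione from A2 | C/C=C(\C)C(=O)O[C@H]1C[C@@](C)(OC(C)=O)C(=O)CC/C(C)=C/[C@@H](O[Si](C)(C)C(C)(C)C)C1=O
A4 | alternative 3 | 2-ethynyl-4-methyl-1-(prop-1-en-2-yl)-3,4-bis(triethylsilyloxy)cyclohexan-1-ol (C1–OH cis to ethynyl, 4,5-trans-diol, ethynyl trans to C5–O) | C=C(C)[C@]1(O)CC[C@@](C)(O[Si](CC)(CC)CC)[C@H](O[Si](CC)(CC)CC)[C@H]1C#C
A5 | alternative 3 | ten-membered C6=C7=C8 allene with C1 ketone, (10R)-acetate and 4,5-bis(triethylsilyloxy) groups | O=C1CC[C@@](C)(O[Si](CC)(CC)CC)[C@H](O[Si](CC)(CC)CC)C([H])=[C@@]=C([H])C[C@@]1(C)OC(C)=O
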